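**Plan**

- Labels: ring A is O1, C2 (CMe2), C3=C4, C5 (CHOH), C6 (C–CH3, carries ring B). Ring B is C1' (on C6) to C6', with C4' = C(CH3)Cl and C5' = CHBr.
- Cuts: first C5–O (back to an allylic CH2), then O1–C6 and C5–C6 together. This works because C6 carries O1, C5, CH3 and C1' and no hydrogen, so it is the carbonyl carbon of a ring B methyl ketone; O1 and C2–C5 are then a tertiary homoallylic alcohol with silicon on C3.
- Ring B: the equatorial C4'–Cl/C5'–Br pair is traced through a 1,2-interchange of the two halogens to the trans-diaxial isomer (Br on C4', Cl on C5'), and from there to trans-limonene oxide and (S)-limonene.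
- Forward order: ring B is bought and given its halogens (steps 1–6), the chiral silane is made (steps 7–10), ring A is closed in one operation (step 11), and the C5 hydroxyl is added last (step 12).
- Stereochemistry: C1' comes from (S)-limonene. C4' and C5' are relayed from C1' by trans-diaxial openings and the stereospecific interchange (a direct BrCl addition is expected to give the other, diaxial diastereomer). C6 comes from the silicon-bearing carbon (Rh-catalysed Si–H insertion) through an anti SE2' chair. C5 comes from C6 by a suprafacial SeO2 ene/[2,3] sequence.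

Key step: step 11

Assumption: for Rh2(DOSP)4, dirhodium tetrakis[N-(4-dodecylphenylsulfonyl)prolinate], the ligand antipode that furnishes the (S)-α-silyl ester 12 is the one used.

**Route**

Step 1
Reactants: 1 (S)-limonene
Product: 2 (1R,2R,4S)-2-bromo-1-methyl-4-(prop-1-en-2-yl)cyclohexan-1-ol
Conditions: NBS (1.1 equiv), acetone/H2O 4:1, 0 °C
Reagents that add atoms: N-bromosuccinimide, O=C1CCC(=O)N1Br; water, O
Why: Bromohydrin formation: the trisubstituted ring alkene is the more nucleophilic one, and water opens the bromonium ion at the tertiary carbon in the trans-diaxial (Fürst–Plattner) sense with the isopropenyl-bearing carbon as equatorial anchor, so OH ends axial on the face of the isopropenyl group and Br axial on the other face, as established for limonene.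

Step 2
Reactants: 2 (1R,2R,4S)-2-bromo-1-methyl-4-(prop-1-en-2-yl)cyclohexan-1-ol
Product: 3 (1R,4S,6S)-1-methyl-4-(prop-1-en-2-yl)-7-oxabicyclo[4.1.0]heptane (trans-limonene 1,2-oxide)
Conditions: NaOH (2 M aq), MeOH, rt
Reagents that add atoms: none
Why: Intramolecular Williamson etherification: the axial alkoxide displaces the antiperiplanar axial bromide with inversion at C5', which places the epoxide oxygen on the face of the isopropenyl group.

Step 3
Reactants: 3 (1R,4S,6S)-1-methyl-4-(prop-1-en-2-yl)-7-oxabicyclo[4.1.0]heptane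
Product: 4 (1R,2R,4S)-2-chloro-1-methyl-4-(prop-1-en-2-yl)cyclohexan-1-ol
Conditions: LiCl, AcOH, THF, rt
Reagents that add atoms: lithium chloride, [Li+].[Cl-]
Why: Acid-assisted SN2 epoxide opening: chloride enters at the secondary carbon C5' anti to oxygen, which is both the less hindered site and the only trans-diaxial mode that keeps the side chain equatorial, so C5' is inverted (Cl axial, trans to the side chain) and the tertiary C–O bond is untouched; the isopropenyl group is inert to this buffered medium.

Step 4
Reactants: 4 (1R,2R,4S)-2-chloro-1-methyl-4-(prop-1-en-2-yl)cyclohexan-1-ol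
Product: 6 1-[(1S,3R,4R)-3-chloro-4-hydroxy-4-methylcyclohexyl]ethan-1-one, via ozonide 5 (not isolated)
Conditions: O3, CH2Cl2, −78 °C; then Me2S, −78 °C to rt
Reagents that add atoms: ozone, O=[O+][O-]
Why: Ozonolysis with reductive work-up cleaves the only alkene, the isopropenyl group, to the methyl ketone; alcohol and chloride are inert and no stereocentre is touched.

Step 5
Reactants: 6 1-[(1S,3R,4R)-3-chloro-4-hydroxy-4-methylcyclohexyl]ethan-1-one
Product: 7 1-[(1S,3R,4R)-4-bromo-3-chloro-4-methylcyclohexyl]ethan-1-one
Conditions: TMSBr (1.5 equiv), CH2Cl2, 0 °C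
Reagents that add atoms: bromotrimethylsilane, C[Si](C)(C)Br
Why: SN1 substitution of a tertiary alcohol: the tertiary cation, bridged by the antiperiplanar axial chlorine, is captured by bromide from the axial direction anti to that chlorine, so C–O is replaced by C–Br with retention and the trans-diaxial dihalide results; C1' is the more stable epimer in 6 and 7 and is not endangered by the acid.

Step 6
Reactants: 7 1-[(1S,3R,4R)-4-bromo-3-chloro-4-methylcyclohexyl]ethan-1-one
Product: 8 1-[(1S,3S,4S)-3-bromo-4-chloro-4-methylcyclohexyl]ethan-1-one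
Conditions: PhCl, CaCO3 (powder), 130 °C, sealed tube; recovered 7 is returned to the step
Reagents that add atoms: none
Why: Thermal diaxial-to-diequatorial rearrangement of a vicinal dihalide (1,2-dyotropic halogen interchange): the antiperiplanar C–Br and C–Cl bonds of 7 exchange carbons, bromine moving on the upper face from C4' to C5' and chlorine on the lower face from C5' to C4' with inversion at both centres, which can only give the 3S,4S isomer with both halogens equatorial; chlorine on the tertiary carbon and the more polar diequatorial dihalide should be favoured, and CaCO3 removes HBr so that C1' of 8 is not epimerised by enolisation.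

Step 7
Reactants: 9 methyl but-3-enoate
Product: 10 methyl 2-diazobut-3-enoate
Conditions: p-ABSA (4-acetamidobenzenesulfonyl azide), DBU, MeCN, 0 °C; kept cold and used at once
Reagents that add atoms: 4-acetamidobenzenesulfonyl azide, CC(=O)Nc1ccc(cc1)S(=O)(=O)N=[N+]=[N-]
Why: Regitz diazo transfer to the α-carbon of the extended enolate of a β,γ-unsaturated ester; the vinyldiazoacetate cyclises to a pyrazole on standing, hence the cold, immediate use.

Step 8
Reactants: 10 methyl 2-diazobut-3-enoate; 11 dimethylphenylsilane
Product: 12 methyl (2S)-2-[dimethyl(phenyl)silyl]but-3-enoate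
Conditions: Rh2(DOSP)4 (1 mol %, whichever enantiomer leads to the 2S ester), pentane, −78 °C, slow addition of 10
Reagents that add atoms: none
Why: Carbenoid Si–H insertion of a vinyl (donor/acceptor) rhodium carbenoid: the concerted three-centre insertion outruns cyclopropanation and dimerisation at −78 °C, and the chiral prolinate ligands select the carbenoid face, which sets the silicon-bearing stereocentre as S.

Step 9
Reactants: 12 methyl (2S)-2-[dimethyl(phenyl)silyl]but-3-enoate
Product: 14 (3S)-3-[dimethyl(phenyl)silyl]-2-methylpent-4-en-2-ol, via silyl methyl ketone 13 (not isolated)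
Conditions: MeMgBr (3 equiv), CeCl3 (anhydrous), THF, −78 to 0 °C; aq NH4Cl
Reagents that add atoms: methylmagnesium bromide, C[Mg]Br
Why: Double 1,2-addition of a cerium-modified Grignard reagent to the ester: the weakly basic organocerium species avoids deprotonation of the acidic α-silyl allylic C–H (racemisation, conjugation), and the magnesium/cerium alkoxide of the β-hydroxysilane does not undergo Peterson elimination in the cold; the stereocentre is not involved.

Step 10
Reactants: 14 (3S)-3-[dimethyl(phenyl)silyl]-2-methylpent-4-en-2-ol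
Product: 15 dimethyl(phenyl)[(3S)-2-methyl-2-(trimethylsilyloxy)pent-4-en-3-yl]silane
Conditions: N-(trimethylsilyl)imidazole, CH2Cl2, rt
Reagents that add atoms: N-(trimethylsilyl)imidazole, C[Si](C)(C)n1ccnc1
Why: Silylation of a hindered tertiary alcohol with a neutral silyl-transfer reagent, which avoids the acid that would trigger Peterson elimination of the β-hydroxysilane.

Step 11
Reactants: 8 1-[(1S,3S,4S)-3-bromo-4-chloro-4-methylcyclohexyl]ethan-1-one; 15 dimethyl(phenyl)[(3S)-2-methyl-2-(trimethylsilyloxy)pent-4-en-3-yl]silane (1.3 equiv)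
Product: 18 (2S)-2-[(1S,3S,4S)-3-bromo-4-chloro-4-methylcyclohexyl]-2,6,6-trimethyl-3,6-dihydro-2H-pyran, via mixed silyl ketal 16 (not isolated), via oxocarbenium triflate 17 (not isolated)
Conditions: TMSOTf (1.0 equiv), 2,6-di-tert-butyl-4-methylpyridine (0.2 equiv), CH2Cl2, −78 to −40 °C; aq NaHCO3
Reagents that add atoms: none
Why: Proposed new method: TMSOTf silylates the ketone oxygen of 8, the silyl ether oxygen of 15 adds to give the mixed silyl ketal 16, loss of hexamethyldisiloxane gives the C6=O1 oxocarbenium ion 17, and its vinyl terminus C5 attacks C6 while the C3–Si bond stabilises the developing C4 cation, after which silicon leaves and C3=C4 remains; the closest known reaction type is the TMSOTf-mediated [4+2] annulation (intramolecular silyl-modified Sakurai reaction) of β-silyloxy allylsilanes with aldehydes to dihydropyrans, here extended to a ketone and a tertiary carbinol. Ring A closes in a 6-endo-trig chair in which the C3–Si bond is axial and anti to the forming C5–C6 bond (anti SE2'). The new stereocentre C6 is fixed by the silicon-bearing carbon of 15, because in that chair the axial site on C6 is 1,3-diaxial to a C2 methyl, so the small C6 methyl goes axial and ring B equatorial, which gives 2S. The step needs O-condensation and ring closure to outrun open-chain allyl transfer and acid-type Peterson loss of the β-silyl tertiary ether: TMSOTf alone does not activate a ketone enough for direct allylation, the gem-dimethyl group (Thorpe–Ingold effect) speeds the closure, and low temperature with a hindered pyridine keeps triflic acid away. The tertiary chloride should survive because the gauche β-bromine retards its ionisation, and the cold, base-poor medium should leave the enolisable C1' centre of 8 alone.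

Step 12
Reactants: 18 (2S)-2-[(1S,3S,4S)-3-bromo-4-chloro-4-methylcyclohexyl]-2,6,6-trimethyl-3,6-dihydro-2H-pyran
Product: 19 (2R,3R)-2-[(1S,3S,4S)-3-bromo-4-chloro-4-methylcyclohexyl]-2,6,6-trimethyl-3,6-dihydro-2H-pyran-3-ol
Conditions: SeO2 (0.5 equiv), t-BuOOH (3 equiv), CH2Cl2, rt, stopped before over-oxidation
Reagents that add atoms: selenium dioxide, O=[Se]=O; tert-butyl hydroperoxide, CC(C)(C)OO
Why: Riley-type allylic hydroxylation: the only allylic C–H bonds are at C5, selenium adds to C3 and takes the pseudoaxial C5–H from the ring face that is free of the pseudoaxial C2 and C6 methyls (ene reaction), and the [2,3]-sigmatropic shift returns oxygen to C5 on that same face with C3=C4 restored, i.e. cis to ring B and trans to the C6 methyl; a C5 ketone/hydride sequence is avoided because hydride would be expected to enter anti to the axial C6 methyl and give the C5 epimer.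

**Compound list**

1 | (S)-limonene, (4S)-1-methyl-4-(prop-1-en-2-yl)cyclohex-1-ene | CC(=C)[C@H]1CCC(C)=CC1 | starting material
2 | (1R,2R,4S)-2-bromo-1-methyl-4-(prop-1-en-2-yl)cyclohexan-1-ol | CC(=C)[C@H]1CC[C@@](C)(O)[C@H](Br)C1 | intermediate
3 | (1R,4S,6S)-1-methyl-4-(prop-1-en-2-yl)-7-oxabicyclo[4.1.0]heptane (trans-limonene 1,2-oxide) | CC(=C)[C@H]1CC[C@@]2(C)O[C@H]2C1 | intermediate
4 | (1R,2R,4S)-2-chloro-1-methyl-4-(prop-1-en-2-yl)cyclohexan-1-ol | CC(=C)[C@H]1CC[C@@](C)(O)[C@H](Cl)C1 | intermediate
5 | 3-[(1S,3R,4R)-3-chloro-4-hydroxy-4-methylcyclohexyl]-3-methyl-1,2,4-trioxolane (ozonide, both epimers at the trioxolane carbon) | CC1(OOCO1)[C@H]2CC[C@@](C)(O)[C@H](Cl)C2 | intermediate (not isolated)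
6 | 1-[(1S,3R,4R)-3-chloro-4-hydroxy-4-methylcyclohexyl]ethan-1-one | CC(=O)[C@H]1CC[C@@](C)(O)[C@H](Cl)C1 | intermediate
7 | 1-[(1S,3R,4R)-4-bromo-3-chloro-4-methylcyclohexyl]ethan-1-one (Br and Cl trans-diaxial) | CC(=O)[C@H]1CC[C@@](C)(Br)[C@H](Cl)C1 | intermediate
8 | 1-[(1S,3S,4S)-3-bromo-4-chloro-4-methylcyclohexyl]ethan-1-one (Br and Cl trans-diequatorial) | CC(=O)[C@H]1CC[C@](C)(Cl)[C@@H](Br)C1 | intermediate
9 | methyl but-3-enoate | COC(=O)CC=C | starting material
10 | methyl 2-diazobut-3-enoate | COC(=O)C(=[N+]=[N-])C=C | intermediate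
11 | dimethylphenylsilane | C[SiH](C)c1ccccc1 | starting material
12 | methyl (2S)-2-[dimethyl(phenyl)silyl]but-3-enoate | COC(=O)[C@@H]([Si](C)(C)c1ccccc1)C=C | intermediate
13 | (3S)-3-[dimethyl(phenyl)silyl]pent-4-en-2-one | CC(=O)[C@@H]([Si](C)(C)c1ccccc1)C=C | intermediate (not isolated)
14 | (3S)-3-[dimethyl(phenyl)silyl]-2-methylpent-4-en-2-ol | CC(C)(O)[C@@H]([Si](C)(C)c1ccccc1)C=C | intermediate
15 | dimethyl(phenyl)[(3S)-2-methyl-2-(trimethylsilyloxy)pent-4-en-3-yl]silane | CC(C)(O[Si](C)(C)C)[C@@H]([Si](C)(C)c1ccccc1)C=C | intermediate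
16 | mixed silyl ketal: the (3S)-3-[dimethyl(phenyl)silyl]-2-methylpent-4-en-2-yl ether of 1-[(1S,3S,4S)-3-bromo-4-chloro-4-methylcyclohexyl]-1-(trimethylsilyloxy)ethanol (both epimers at the ketal carbon) | C[Si](C)(C)OC(C)([C@H]1CC[C@](C)(Cl)[C@@H](Br)C1)OC(C)(C)[C@@H]([Si](C)(C)c1ccccc1)C=C | intermediate (not isolated)
17 | oxocarbenium triflate: {1-[(1S,3S,4S)-3-bromo-4-chloro-4-methylcyclohexyl]ethylidene}[(3S)-3-[dimethyl(phenyl)silyl]-2-methylpent-4-en-2-yl]oxonium trifluoromethanesulfonate (reacting geometry: ring B anti to the O-alkyl group) | CC(=[O+]C(C)(C)[C@@H]([Si](C)(C)c1ccccc1)C=C)[C@H]1CC[C@](C)(Cl)[C@@H](Br)C1.[O-]S(=O)(=O)C(F)(F)F | intermediate (not isolated)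
18 | (2S)-2-[(1S,3S,4S)-3-bromo-4-chloro-4-methylcyclohexyl]-2,6,6-trimethyl-3,6-dihydro-2H-pyran | CC1(C)C=CC[C@@](C)([C@H]2CC[C@](C)(Cl)[C@@H](Br)C2)O1 | intermediate
19 | (2R,3R)-2-[(1S,3S,4S)-3-bromo-4-chloro-4-methylcyclohexyl]-2,6,6-trimethyl-3,6-dihydro-2H-pyran-3-ol | CC1(C)C=C[C@@H](O)[C@@](C)([C@H]2CC[C@](C)(Cl)[C@@H](Br)C2)O1 | target

**Count and risks**

Total steps: 12. Longest linear sequence: 8 steps (steps 1–6, 11, 12).

Steps most likely to fail:

1. Step 11. What may go wrong: acid-type Peterson elimination of the β-silyl tertiary ether before it condenses with the hindered ketone; open-chain allyl transfer that would leave C6 uncontrolled; a twist-boat closure that erodes the C6 selectivity; slow ionisation of the tertiary chloride. Fallback with known reactions only, from ketone 8 back to dihydropyran 18: diol-catalysed asymmetric allylboration of 8 (allyldiisopropoxyborane, catalytic 3,3'-dibromo-BINOL, the enantiomer that gives the 2S carbinol) gives (2S)-2-[(1S,3S,4S)-3-bromo-4-chloro-4-methylcyclohexyl]pent-4-en-2-ol F1. Acylation with acryloyl chloride, i-Pr2NEt and DMAP gives its acrylate ester F2. Ring-closing metathesis with the second-generation Grubbs catalyst in toluene at 80 °C gives the α,β-unsaturated δ-lactone F3. MeLi/CeCl3 in THF at −78 °C adds twice to the lactone carbonyl and opens it to the (Z)-ene diol F4. Catalytic camphorsulfonic acid in CH2Cl2 then ionises the tertiary allylic alcohol, the C6 hydroxyl closes O1–C2, and 18 is reached.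

2. Step 6. What may go wrong: loss of HBr from the tertiary bromide at the temperature needed; acid-catalysed enolisation that epimerises C1' of 8 towards its more stable epimer; an equilibrium that stops short of 8. Fallback, from ketone 7 back to dihydropyran 18: the interchange is postponed. Ketone 7, whose C1' configuration is the stable one, is taken with 15 through the conditions of step 11 to give (2S)-2-[(1S,3R,4R)-4-bromo-3-chloro-4-methylcyclohexyl]-2,6,6-trimethyl-3,6-dihydro-2H-pyran F5. In F5, C1' can no longer epimerise and the ring A substituent is a firm equatorial anchor, so the thermal Br/Cl interchange (PhCl, CaCO3, 130 °C) is run there and delivers 18.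

3. Step 12. What may go wrong: a slow ene step at the hindered C3 terminus, over-oxidation to the C5 ketone, and erosion of the facial preference. Fallback, from dihydropyran 18 to target 19 by oxygen transposition: photo-oxygenation (O2, tetraphenylporphyrin, visible light, CH2Cl2) in the presence of Ac2O, pyridine and DMAP gives, by a singlet-oxygen ene reaction that removes the same pseudoaxial C5–H, the C3 hydroperoxide F6. F6 is dehydrated in the flask (Kornblum–DeLaMare type) to the transposed enone (6R)-6-[(1S,3S,4S)-3-bromo-4-chloro-4-methylcyclohexyl]-2,2,6-trimethyl-2H-pyran-3(6H)-one F7. Nucleophilic epoxidation (H2O2, NaOH, MeOH, 0 °C) adds to C5 anti to the axial C6 methyl and gives the epoxy ketone F8 with the oxirane on the ring B face. Wharton transposition (N2H4·H2O, AcOH, MeOH) then gives 19, with the C5–O bond of the epoxide retained.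

**Further compounds**

F1 | step 11 | (2S)-2-[(1S,3S,4S)-3-bromo-4-chloro-4-methylcyclohexyl]pent-4-en-2-ol | C=CC[C@](C)(O)[C@H]1CC[C@](C)(Cl)[C@@H](Br)C1
F2 | step 11 | (2S)-2-[(1S,3S,4S)-3-bromo-4-chloro-4-methylcyclohexyl]pent-4-en-2-yl prop-2-enoate | C=CC[C@](C)(OC(=O)C=C)[C@H]1CC[C@](C)(Cl)[C@@H](Br)C1
F3 | step 11 | (6S)-6-[(1S,3S,4S)-3-bromo-4-chloro-4-methylcyclohexyl]-6-methyl-5,6-dihydro-2H-pyran-2-one | O=C1C=CC[C@@](C)([C@H]2CC[C@](C)(Cl)[C@@H](Br)C2)O1
F4 | step 11 | (3Z,6S)-6-[(1S,3S,4S)-3-bromo-4-chloro-4-methylcyclohexyl]-2-methylhept-3-ene-2,6-diol | CC(C)(O)/C=C\C[C@](C)(O)[C@H]1CC[C@](C)(Cl)[C@@H](Br)C1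
F5 | step 6 | (2S)-2-[(1S,3R,4R)-4-bromo-3-chloro-4-methylcyclohexyl]-2,6,6-trimethyl-3,6-dihydro-2H-pyran | CC1(C)C=CC[C@@](C)([C@H]2CC[C@@](C)(Br)[C@H](Cl)C2)O1
F6 | step 12 | (3S,6R)-6-[(1S,3S,4S)-3-bromo-4-chloro-4-methylcyclohexyl]-3-hydroperoxy-2,2,6-trimethyl-3,6-dihydro-2H-pyran | CC1(C)[C@@H](OO)C=C[C@@](C)([C@H]2CC[C@](C)(Cl)[C@@H](Br)C2)O1
F7 | step 12 | (6R)-6-[(1S,3S,4S)-3-bromo-4-chloro-4-methylcyclohexyl]-2,2,6-trimethyl-2H-pyran-3(6H)-one | CC1(C)C(=O)C=C[C@@](C)([C@H]2CC[C@](C)(Cl)[C@@H](Br)C2)O1
F8 | step 12 | 4,5-epoxide of F7 with the oxirane oxygen cis to ring B and anti to the C6 methyl | CC1(C)C(=O)[C@H]2O[C@H]2[C@@](C)([C@H]3CC[C@](C)(Cl)[C@@H](Br)C3)O1
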